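Whatever electrophile is no longer left free after 15 s, with idle adduct counted as reacted, is what I am after, along with the pH that goes with it.

electrophile 0.067 M; nucleophile 0.0670 M; buffer base 0.201 M; buffer acid 6.70 mM; time 15 s

1. part of the electrophile that has reacted at 15 s
2. pH of the solution at 15 s

    electrophile + nucleophile → acid + target + leaving group (k1 = 0.80 /M/s)
    protonated nucleophile ⇌ nucleophile + acid, settled at all times (K2 = 5.0 × 10⁻⁸ M)
    buffer acid ⇌ buffer base + acid, settled at all times (K3 = 7.9 × 10⁻⁸ M)
    electrophile + leaving group ⇌ idle adduct, settled at all times (K4 = 20 /M)
    nucleophile ⇌ dormant form (K5 = 2.4, k5 = 0.072 /s)
    electrophile + target → side product (k6 = 0.21 /M/s)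

I count turnovers of the main step, in which electrophile and nucleophile give target, leaving group and acid. With its rate constant k, the time constant of electrophile at the charged nucleophile is 18.7 s.

In the first instants the buffer balance holds acid at 2.63 × 10⁻⁹ M. That keeps protonated nucleophile at 5.27% of the free form, so I drop it. At the start there is no target, so no side product.

In the middle the nucleophile relaxes towards the dormant form. Its balance leaves a free share f, and it relaxes with a time constant τ:

f = 29.4%, τ = 9.80 s

This τ is shorter than the time constant of the main step, so the drain comes first.

Free nucleophile therefore acts as if the charge cB had stood for an effective time: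

t_eff = f·t + (1 − f)·τ·(1 − e^(−t/τ)) = 9.83 s

The turnover count, 0.527, is k·cB·t_eff: the lifetimes of electrophile that the draining nucleophile allows.

By the end, treating the loss as pseudo-first-order overstates it, as nucleophile is also consumed. Ignoring idle adduct understates it: the equilibrium constant of adduct formation times the charged electrophile is 1.3. I let these two stand against each other:

c ≈ 1 − e^(−n) = 41.0%

Acid is made in the main step. With both partners falling I take n/(1+n) of the charge, 0.0231 M, and put it on the buffer:

pH ≈ 7.88

The forecast says 42% and 8.05, on these grounds: “The nucleophile drains into its dormant form on about a 10 s timescale while the reaction slows”. Its pH stands above mine.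

The flask gives 44.3% and pH 8.01, so the forecast holds.

In this flask the nucleophile's forward drain to dormant form runs 2.4 times the rate at which the main step uses it at 15.0 s. The flask ends with 26% of its nucleophile free, less than its 56% of electrophile. That drain is what the count 0.527 carries, with 9.83 s in place of 15 s. The neighbour charged with 0.17 M of nucleophile has a count of 1.34, which gives 73.7%, and that flask reaches 72.6%.

Its constants are invented; the result is computed.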